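The bicyclo[3.3.1]nonane core is opened at C9–C1 and C6–C7, which gives an open-chain 2-aroyl-1,3-diketone: quaternary C5 carries the lavandulyl group, the C9 ester and a C6 acetate arm; C1 carries the prenyl group and the gem-dimethyl carbon C8 with an alkynoate (C7). The key step exploits that C9 and C6 are both on C5 and that C1 and C7 are both on C8: one treatment with base closes ring A (C1–C2–C3–C4–C5–C9) by Claisen acylation of C1 by C9 and then ring B (C5–C6–C7–C8–C1–C9) by Michael addition of the C6 ester enolate to C7. C7 stays trigonal, so its hydrogen is added afterwards from the exo face, which puts the later prenyl group endo.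

Key step: step 12

Remark: (R)-lavandulol, 3-(allyloxy)benzoic acid and 5-isopropylidene Meldrum's acid are taken as purchasable; atoms are numbered as in the bicyclo[3.3.1]nonane name of the target (C1 and C5 bridgeheads, C9 bridging ketone), and "lavandulyl" means 5-methyl-2-(prop-1-en-2-yl)hex-4-en-1-yl.

Step 1
Reactants: 1 (R)-lavandulol
Product: 2 (R)-lavandulyl iodide
Conditions: PPh3, I2, imidazole, CH2Cl2, 0 °C → rt
Reagents that add atoms: iodine, II
Why: Appel-type iodination of a primary alcohol takes place at the CH2 group only, so the stereocentre of 1 is carried over unchanged.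

Step 2
Reactants: 3 methyl acetoacetate; 2 (R)-lavandulyl iodide
Product: 4 methyl 2-[(2S)-lavandulyl]-3-oxobutanoate (C2 epimers)
Conditions: NaH, THF/DMF, 0 → 60 °C
Reagents that add atoms: none
Why: Acetoacetic ester alkylation, in which the sodium enolate of 3 is C-alkylated by the primary iodide; the new CH centre is left as a mixture because it becomes trigonal in step 3.

Step 3
Reactants: 4 methyl 2-[(2S)-lavandulyl]-3-oxobutanoate; 5 D-valine tert-butyl ester
Product: 6 (Z)-enamino ester of 4 and 5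
Conditions: BF3·OEt2 (cat.), benzene, reflux, Dean–Stark trap
Reagents that add atoms: none
Why: Acid-catalysed condensation of the β-keto ester with the primary amine should give the hydrogen-bonded (Z)-enamino ester, which places the valine stereocentre next to the future quaternary carbon.

Step 4
Reactants: 6 (Z)-enamino ester; 7 allyl bromoacetate
Product: 9 4-allyl 1-methyl (2R)-2-acetyl-2-[(2S)-lavandulyl]butanedioate, via alkylated ketimine 8 (not isolated)
Conditions: LiN(i-Pr)2 (LDA), toluene, −78 °C; HMPA; 7, −78 → −40 °C; then 10% aq. citric acid, rt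
Reagents that add atoms: water, O
Why: Asymmetric alkylation of a chiral lithio-enamino ester in which lithium is chelated by the enamine nitrogen and the tert-butyl ester and the isopropyl group shields one face; the donor ligand (HMPA here, THF is expected to reverse the sense) is chosen so that 7 enters the face that makes quaternary C5 (R), and mild acid then hydrolyses the ketimine.

Step 5
Reactants: 10 3-(allyloxy)benzoic acid
Product: 11 3-(allyloxy)benzoyl chloride
Conditions: (COCl)2, DMF (cat.), CH2Cl2, 0 °C → rt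
Reagents that add atoms: oxalyl chloride, O=C(Cl)C(Cl)=O
Why: Acid chloride formation under Vilsmeier catalysis, to which the allyl aryl ether is inert.

Step 6
Reactants: 9 4-allyl 1-methyl (2R)-2-acetyl-2-[(2S)-lavandulyl]butanedioate; 11 3-(allyloxy)benzoyl chloride
Product: 12 4-allyl 1-methyl (2R)-2-{3-[3-(allyloxy)phenyl]-3-oxopropanoyl}-2-[(2S)-lavandulyl]butanedioate
Conditions: MgBr2·OEt2, i-Pr2NEt, CH2Cl2, rt
Reagents that add atoms: none
Why: Soft-enolization Claisen acylation, in which magnesium chelation by the β-keto ester lets the amine enolize only the methyl ketone and the magnesium enolate is C-acylated by 11 to the 1,3-diketone.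

Step 7
Reactants: 13 5-isopropylidene Meldrum's acid; 14 ethynylmagnesium bromide
Product: 15 2,2-dimethyl-5-(2-methylbut-3-yn-2-yl)-1,3-dioxane-4,6-dione
Conditions: THF, −20 °C → rt; aq. HCl
Reagents that add atoms: none
Why: Conjugate (1,4) addition of an alkynyl Grignard reagent to the doubly activated alkylidene Meldrum's acid builds the quaternary propargylic carbon C8.

Step 8
Reactants: 15 2,2-dimethyl-5-(2-methylbut-3-yn-2-yl)-1,3-dioxane-4,6-dione
Product: 16 3,3-dimethylpent-4-ynoic acid
Conditions: DMF/H2O (10:1), 110 °C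
Reagents that add atoms: water, O
Why: Hydrolysis of the Meldrum's acid to the malonic acid followed by thermal decarboxylation leaves the mono-acid, and the terminal alkyne is inert.

Step 9
Reactants: 16 3,3-dimethylpent-4-ynoic acid; 17 prenyl bromide; 18 methyl chloroformate
Product: 20 6-methoxy-3,3-dimethyl-2-(3-methylbut-2-en-1-yl)-6-oxohex-4-ynoic acid (racemic), via dilithium carboxylate-acetylide 19 (not isolated)
Conditions: LiN(i-Pr)2 (3.2 equiv), THF/DMPU, −78 → 0 °C; 17, −78 °C → rt; then 18, −78 °C; aq. NaHCO3, then dilute HCl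
Reagents that add atoms: none
Why: The trianion (carboxylate, acetylide, α-carbanion) should be alkylated by prenyl bromide at the far more nucleophilic enediolate carbon (C1, racemic on purpose because it is re-enolized in step 12), and the remaining lithium acetylide is then C-acylated by methyl chloroformate to the alkynoate.

Step 10
Reactants: 20 6-methoxy-3,3-dimethyl-2-(3-methylbut-2-en-1-yl)-6-oxohex-4-ynoic acid
Product: 21 methyl 6-chloro-4,4-dimethyl-5-(3-methylbut-2-en-1-yl)-6-oxohex-2-ynoate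
Conditions: (COCl)2, DMF (cat.), CH2Cl2, 0 °C
Reagents that add atoms: oxalyl chloride, O=C(Cl)C(Cl)=O
Why: Acid chloride formation under Vilsmeier catalysis at 0 °C, which the alkynoate and the prenyl group should survive.

Step 11
Reactants: 12 4-allyl 1-methyl (2R)-2-{3-[3-(allyloxy)phenyl]-3-oxopropanoyl}-2-[(2S)-lavandulyl]butanedioate; 21 methyl 6-chloro-4,4-dimethyl-5-(3-methylbut-2-en-1-yl)-6-oxohex-2-ynoate
Product: 22 open-chain triketone (enol form): 4-allyl 1-methyl (2R)-2-{2-[3-(allyloxy)benzoyl]-8-methoxy-5,5-dimethyl-4-(3-methylbut-2-en-1-yl)-3,8-dioxooct-6-ynoyl}-2-[(2S)-lavandulyl]butanedioate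
Conditions: MgCl2, pyridine, CH2Cl2, 0 °C → rt
Reagents that add atoms: none
Why: Magnesium-mediated C-acylation of a 1,3-diketone, in which the chelated magnesium diketonate reacts at carbon to give the triacylmethane, so that C3 is already blocked by the aroyl group when the alkynoate is brought in.

Step 12
Reactants: 22 open-chain triketone
Product: 24 allyl (1R,5R)-3-[3-(allyloxy)benzoyl]-4-hydroxy-7-(2-methoxy-2-oxoethylidene)-8,8-dimethyl-1-(3-methylbut-2-en-1-yl)-5-[(2S)-lavandulyl]-2,9-dioxobicyclo[3.3.1]non-3-ene-6-carboxylate (C6 epimers), via ring A monocycle 23 (not isolated)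
Conditions: LiN(i-Pr)2 (3.3 equiv), THF, −78 → 0 °C; AcOH, −78 °C
Reagents that add atoms: none
Why: Anionic domino of a Dieckmann-type Claisen cyclization and an intramolecular Michael addition: the base forms the triketonate, then removes an α-proton of the C6 ester and the C1 proton; the C1 carbanion attacks the C9 methyl ester in a 6-exo-trig closure that completes ring A (C1–C2–C3–C4–C5–C9) and expels methoxide, after which the C6 ester enolate adds to alkyne carbon C7 in a 6-exo-dig closure that completes ring B (C5–C6–C7–C8–C1–C9). The closest known reactions are the Claisen cyclization of 3,5-diketo esters to acylcyclohexane-1,3,5-triones and the intramolecular Michael addition of ester enolates to alkynoates. C1 is the one lasting stereocentre formed, and it is controlled by the preset C5 centre, because ring B can close only when the C8 arm on C1 and the C6 arm on C5 are cis. This cis relation should be favoured in the Claisen transition state, where the bulky C8 group lies anti to C3 on the enolate (pseudo-equatorial) and the lithium-bridged C6 enolate stays in the plane next to the C4 oxygen; this preference is an expectation, not an established rule, and any trans monocycle stays uncyclized. Chemoselectivity should be secured by ring size (C1 reaches only C9 and C6 only C7 through six-membered transition states), by the enolate form of the C6 ester and of the triketone, which protects both from attack, and by the aroyl group on C3, which blocks C3 as a competing Michael donor. C6 (epimeric) and the alkene geometry are of no consequence because both are erased in steps 13 and 14, and C7 is kept trigonal on purpose so that its hydrogen can be delivered last.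

Step 13
Reactants: 24 bicyclic allyl ester
Product: 26 methyl 2-[(1R,5R)-4-hydroxy-3-(3-hydroxybenzoyl)-8,8-dimethyl-1-(3-methylbut-2-en-1-yl)-5-[(2S)-lavandulyl]-2,9-dioxobicyclo[3.3.1]non-3-en-7-ylidene]acetate, via carboxylic acid 25 (not isolated)
Conditions: Pd(PPh3)4 (5 mol %), morpholine, THF, rt → 50 °C; then DBU, rt
Reagents that add atoms: none
Why: Tsuji–Trost deallylation, in which zerovalent palladium ionizes the allyl ester and the allyl aryl ether and morpholine takes up both allyl groups; the freed acid is a vinylogous malonic half-ester that should lose CO2 on warming, and DBU brings the alkene into conjugation with the methyl ester.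

Step 14
Reactants: 26 alkylidene ester
Product: 27 methyl 2-[(1R,5R,7S)-4-hydroxy-3-(3-hydroxybenzoyl)-8,8-dimethyl-1-(3-methylbut-2-en-1-yl)-5-[(2S)-lavandulyl]-2,9-dioxobicyclo[3.3.1]non-3-en-7-yl]acetate
Conditions: Cu(OAc)2·H2O (5 mol %), 1,2-bis(diphenylphosphino)benzene (5 mol %), (EtO)2MeSiH, t-BuOH, toluene, rt; aq. NH4F
Reagents that add atoms: none
Why: Copper hydride 1,4-reduction of the β,β-disubstituted enoate, in which the bulky ligated CuH should deliver hydride to C7 from the open exo face (the endo face is covered by ring A and its aroyl group), which sets C7 with the CH2CO2Me arm endo, cis to the C2–C4 bridge.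

Step 15
Reactants: 27 saturated methyl ester
Product: 28 2-[(1R,5R,7S)-4-hydroxy-3-(3-hydroxybenzoyl)-8,8-dimethyl-1-(3-methylbut-2-en-1-yl)-5-[(2S)-lavandulyl]-2,9-dioxobicyclo[3.3.1]non-3-en-7-yl]acetaldehyde
Conditions: i-Bu2AlH (3.3 equiv), CH2Cl2, −78 °C; aq. potassium sodium tartrate
Reagents that add atoms: none
Why: Partial reduction of the unhindered methyl ester to the aldehyde through a stable aluminium hemiacetal at −78 °C; the triketone and the phenol are protected as aluminium salts and the C9 ketone is shielded by two quaternary carbons.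

Step 16
Reactants: 28 aldehyde; 29 isopropyltriphenylphosphonium iodide
Product: 30 (1R,5R,7R)-4-hydroxy-3-(3-hydroxybenzoyl)-8,8-dimethyl-1,7-bis(3-methylbut-2-en-1-yl)-5-[(2S)-5-methyl-2-(prop-1-en-2-yl)hex-4-en-1-yl]bicyclo[3.3.1]non-3-ene-2,9-dione (target)
Conditions: 29, n-BuLi, THF, 0 °C; then 28, −78 °C → rt; aq. NH4Cl
Reagents that add atoms: none
Why: Wittig olefination with the non-stabilized isopropylidene ylide turns the CH2CHO arm into the prenyl group (no E/Z issue); the enolate and phenolate formed by excess ylide and the hindered C9 ketone should not react.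

Compound list
1 | (R)-lavandulol, (2R)-5-methyl-2-(prop-1-en-2-yl)hex-4-en-1-ol | C=C(C)[C@@H](CC=C(C)C)CO | starting material
2 | (R)-lavandulyl iodide, (2R)-1-iodo-5-methyl-2-(prop-1-en-2-yl)hex-4-ene | C=C(C)[C@@H](CC=C(C)C)CI | intermediate
3 | methyl acetoacetate | CC(=O)CC(=O)OC | starting material
4 | methyl 2-[(2S)-lavandulyl]-3-oxobutanoate (C2 epimers) | C=C(C)[C@@H](CC=C(C)C)CC(C(C)=O)C(=O)OC | intermediate
5 | D-valine tert-butyl ester | CC(C)[C@@H](N)C(=O)OC(C)(C)C | starting material
6 | methyl (2Z)-3-{[(2R)-1-tert-butoxy-3-methyl-1-oxobutan-2-yl]amino}-2-[(2S)-lavandulyl]but-2-enoate | C=C(C)[C@@H](CC=C(C)C)C/C(C(=O)OC)=C(\C)N[C@H](C(C)C)C(=O)OC(C)(C)C | intermediate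
7 | allyl bromoacetate | C=CCOC(=O)CBr | starting material
8 | alkylated ketimine (N-valine tert-butyl ester imine of 9) | C=C(C)[C@@H](CC=C(C)C)C[C@@](CC(=O)OCC=C)(C(C)=N[C@H](C(C)C)C(=O)OC(C)(C)C)C(=O)OC | intermediate
9 | 4-allyl 1-methyl (2R)-2-acetyl-2-[(2S)-lavandulyl]butanedioate | C=C(C)[C@@H](CC=C(C)C)C[C@@](CC(=O)OCC=C)(C(C)=O)C(=O)OC | intermediate
10 | 3-(allyloxy)benzoic acid | C=CCOc1cccc(c1)C(=O)O | starting material
11 | 3-(allyloxy)benzoyl chloride | C=CCOc1cccc(c1)C(=O)Cl | intermediate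
12 | 4-allyl 1-methyl (2R)-2-{3-[3-(allyloxy)phenyl]-3-oxopropanoyl}-2-[(2S)-lavandulyl]butanedioate | C=C(C)[C@@H](CC=C(C)C)C[C@@](CC(=O)OCC=C)(C(=O)CC(=O)c1cccc(OCC=C)c1)C(=O)OC | intermediate
13 | 5-isopropylidene Meldrum's acid, 2,2-dimethyl-5-(propan-2-ylidene)-1,3-dioxane-4,6-dione | CC(C)=C1C(=O)OC(C)(C)OC1=O | starting material
14 | ethynylmagnesium bromide | C#C[Mg]Br | starting material
15 | 2,2-dimethyl-5-(2-methylbut-3-yn-2-yl)-1,3-dioxane-4,6-dione | C#CC(C)(C)C1C(=O)OC(C)(C)OC1=O | intermediate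
16 | 3,3-dimethylpent-4-ynoic acid | C#CC(C)(C)CC(=O)O | intermediate
17 | prenyl bromide, 1-bromo-3-methylbut-2-ene | CC(C)=CCBr | starting material
18 | methyl chloroformate | COC(=O)Cl | starting material
19 | dilithium salt of 3,3-dimethyl-2-(3-methylbut-2-en-1-yl)pent-4-ynoic acid (lithium carboxylate, lithium acetylide; racemic) | [Li]C#CC(C)(C)C(CC=C(C)C)C(=O)O[Li] | intermediate
20 | 6-methoxy-3,3-dimethyl-2-(3-methylbut-2-en-1-yl)-6-oxohex-4-ynoic acid (racemic) | COC(=O)C#CC(C)(C)C(CC=C(C)C)C(=O)O | intermediate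
21 | methyl 6-chloro-4,4-dimethyl-5-(3-methylbut-2-en-1-yl)-6-oxohex-2-ynoate (racemic) | COC(=O)C#CC(C)(C)C(CC=C(C)C)C(=O)Cl | intermediate
22 | open-chain triketone (enol form, C1 epimers): 4-allyl 1-methyl (2R)-2-{2-[3-(allyloxy)benzoyl]-8-methoxy-5,5-dimethyl-4-(3-methylbut-2-en-1-yl)-3,8-dioxooct-6-ynoyl}-2-[(2S)-lavandulyl]butanedioate | C=C(C)[C@@H](CC=C(C)C)C[C@@](CC(=O)OCC=C)(C(O)=C(C(=O)c1cccc(OCC=C)c1)C(=O)C(CC=C(C)C)C(C)(C)C#CC(=O)OC)C(=O)OC | intermediate
23 | ring A monocycle: 2-[3-(allyloxy)benzoyl]cyclohexane-1,3,5-trione (enol form) with quaternary C1 (prenyl and CMe2–C≡C–CO2Me) and quaternary C5 ((2S)-lavandulyl and CH2CO2allyl), (1R,5R), the alkynoate arm and the acetate arm cis | C=C(C)[C@@H](CC=C(C)C)C[C@@]1(CC(=O)OCC=C)C(O)=C(C(=O)c2cccc(OCC=C)c2)C(=O)[C@](CC=C(C)C)(C(C)(C)C#CC(=O)OC)C1=O | intermediate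
24 | allyl (1R,5R)-3-[3-(allyloxy)benzoyl]-4-hydroxy-7-(2-methoxy-2-oxoethylidene)-8,8-dimethyl-1-(3-methylbut-2-en-1-yl)-5-[(2S)-lavandulyl]-2,9-dioxobicyclo[3.3.1]non-3-ene-6-carboxylate (C6 epimers, alkene geometry open) | C=C(C)[C@@H](CC=C(C)C)C[C@@]12C(C(=O)OCC=C)C(=CC(=O)OC)C(C)(C)[C@@](CC=C(C)C)(C(=O)C(C(=O)c3cccc(OCC=C)c3)=C1O)C2=O | intermediate
25 | (1R,5R)-4-hydroxy-3-(3-hydroxybenzoyl)-7-(2-methoxy-2-oxoethylidene)-8,8-dimethyl-1-(3-methylbut-2-en-1-yl)-5-[(2S)-lavandulyl]-2,9-dioxobicyclo[3.3.1]non-3-ene-6-carboxylic acid | C=C(C)[C@@H](CC=C(C)C)C[C@@]12C(C(=O)O)C(=CC(=O)OC)C(C)(C)[C@@](CC=C(C)C)(C(=O)C(C(=O)c3cccc(O)c3)=C1O)C2=O | intermediate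
26 | methyl 2-[(1R,5R)-4-hydroxy-3-(3-hydroxybenzoyl)-8,8-dimethyl-1-(3-methylbut-2-en-1-yl)-5-[(2S)-lavandulyl]-2,9-dioxobicyclo[3.3.1]non-3-en-7-ylidene]acetate | C=C(C)[C@@H](CC=C(C)C)C[C@@]12CC(=CC(=O)OC)C(C)(C)[C@@](CC=C(C)C)(C(=O)C(C(=O)c3cccc(O)c3)=C1O)C2=O | intermediate
27 | methyl 2-[(1R,5R,7S)-4-hydroxy-3-(3-hydroxybenzoyl)-8,8-dimethyl-1-(3-methylbut-2-en-1-yl)-5-[(2S)-lavandulyl]-2,9-dioxobicyclo[3.3.1]non-3-en-7-yl]acetate (side chain on C7 endo) | C=C(C)[C@@H](CC=C(C)C)C[C@@]12C[C@@H](CC(=O)OC)C(C)(C)[C@@](CC=C(C)C)(C(=O)C(C(=O)c3cccc(O)c3)=C1O)C2=O | intermediate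
28 | 2-[(1R,5R,7S)-4-hydroxy-3-(3-hydroxybenzoyl)-8,8-dimethyl-1-(3-methylbut-2-en-1-yl)-5-[(2S)-lavandulyl]-2,9-dioxobicyclo[3.3.1]non-3-en-7-yl]acetaldehyde | C=C(C)[C@@H](CC=C(C)C)C[C@@]12C[C@@H](CC=O)C(C)(C)[C@@](CC=C(C)C)(C(=O)C(C(=O)c3cccc(O)c3)=C1O)C2=O | intermediate
29 | isopropyltriphenylphosphonium iodide | CC(C)[P+](c1ccccc1)(c1ccccc1)c1ccccc1.[I-] | starting material
30 | (1R,5R,7R)-4-hydroxy-3-(3-hydroxybenzoyl)-8,8-dimethyl-1,7-bis(3-methylbut-2-en-1-yl)-5-[(2S)-5-methyl-2-(prop-1-en-2-yl)hex-4-en-1-yl]bicyclo[3.3.1]non-3-ene-2,9-dione | C=C(C)[C@@H](CC=C(C)C)C[C@@]12C[C@@H](CC=C(C)C)C(C)(C)[C@@](CC=C(C)C)(C(=O)C(C(=O)c3cccc(O)c3)=C1O)C2=O | target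

Total step count: 16. Longest linear sequence: 11 steps (steps 1, 2, 3, 4, 6, 11, 12, 13, 14, 15, 16).

Steps most likely to fail

Step 12. The Claisen closure at the hindered C1 may be outrun by proton transfer or by a 1,2-acyl shift of the C6 enolate, the Michael closure may stall at the monocycle, or the cis relation between the arms on C1 and C5 may form with low selectivity. The fallback sets out from 22 and comes back at 26. The Claisen closure alone is run (LiN(i-Pr)2, THF, −78 → −40 °C, cold quench) and the ring A monocycle 23 is isolated. Pd(PPh3)4 and morpholine remove both allyl groups to give the monocyclic carboxylic acid F1. N-hydroxypyridine-2-thione and DCC turn it into the thiohydroxamate (Barton) ester F2. Irradiation with visible light in the presence of t-BuSH then brings about Barton decarboxylation; the primary C6 radical should close ring B by 6-exo-dig addition to the alkynoate, and the vinyl radical is reduced by the thiol to 26 directly. A trans isomer of 23 cannot cyclize and is removed at this point.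

Step 14. Hydride may be delivered to C7 from the wrong face, or the hindered enoate may resist reduction. The fallback sets out from 26 and comes back at 28. 1,2-Reduction with i-Bu2AlH (CH2Cl2, −78 °C) gives the allylic alcohol F3, and MnO2 oxidizes it to the enal F4. Iminium-catalysed transfer hydrogenation (chiral imidazolidinone salt such as (2R,5R)-5-benzyl-2-tert-butyl-3-methylimidazolidin-4-one·CF3CO2H, diethyl 2,6-dimethyl-1,4-dihydropyridine-3,5-dicarboxylate, CHCl3) then delivers hydride to C7 under catalyst control, with the catalyst enantiomer chosen for exo delivery, and gives aldehyde 28.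

Step 15. Over-reduction to the alcohol or attack of the hydride on the C9 ketone may compete with the partial reduction. The fallback sets out from 27 and comes back at 28. LiOH (THF/H2O) gives the carboxylic acid F5, EDC, DMAP and EtSH give the S-ethyl thioester F6, and Fukuyama reduction (Et3SiH, palladium on carbon, acetone, rt) gives 28.

Further compounds
F1 | step 12 | monocyclic acid: 2-(3-hydroxybenzoyl)cyclohexane-1,3,5-trione (enol form) with C1 (prenyl and CMe2–C≡C–CO2Me) and C5 ((2S)-lavandulyl and CH2CO2H), (1R,5R), arms cis | C=C(C)[C@@H](CC=C(C)C)C[C@@]1(CC(=O)O)C(O)=C(C(=O)c2cccc(O)c2)C(=O)[C@](CC=C(C)C)(C(C)(C)C#CC(=O)OC)C1=O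
F2 | step 12 | 2-thioxopyridin-1(2H)-yl ester (Barton ester) of F1 | C=C(C)[C@@H](CC=C(C)C)C[C@@]1(CC(=O)ON2C=CC=CC2=S)C(O)=C(C(=O)c2cccc(O)c2)C(=O)[C@](CC=C(C)C)(C(C)(C)C#CC(=O)OC)C1=O
F3 | step 14 | (1R,5R)-4-hydroxy-3-(3-hydroxybenzoyl)-7-(2-hydroxyethylidene)-8,8-dimethyl-1-(3-methylbut-2-en-1-yl)-5-[(2S)-lavandulyl]bicyclo[3.3.1]non-3-ene-2,9-dione | C=C(C)[C@@H](CC=C(C)C)C[C@@]12CC(=CCO)C(C)(C)[C@@](CC=C(C)C)(C(=O)C(C(=O)c3cccc(O)c3)=C1O)C2=O
F4 | step 14 | 2-[(1R,5R)-4-hydroxy-3-(3-hydroxybenzoyl)-8,8-dimethyl-1-(3-methylbut-2-en-1-yl)-5-[(2S)-lavandulyl]-2,9-dioxobicyclo[3.3.1]non-3-en-7-ylidene]acetaldehyde | C=C(C)[C@@H](CC=C(C)C)C[C@@]12CC(=CC=O)C(C)(C)[C@@](CC=C(C)C)(C(=O)C(C(=O)c3cccc(O)c3)=C1O)C2=O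
F5 | step 15 | 2-[(1R,5R,7S)-4-hydroxy-3-(3-hydroxybenzoyl)-8,8-dimethyl-1-(3-methylbut-2-en-1-yl)-5-[(2S)-lavandulyl]-2,9-dioxobicyclo[3.3.1]non-3-en-7-yl]acetic acid | C=C(C)[C@@H](CC=C(C)C)C[C@@]12C[C@@H](CC(=O)O)C(C)(C)[C@@](CC=C(C)C)(C(=O)C(C(=O)c3cccc(O)c3)=C1O)C2=O
F6 | step 15 | S-ethyl 2-[(1R,5R,7S)-4-hydroxy-3-(3-hydroxybenzoyl)-8,8-dimethyl-1-(3-methylbut-2-en-1-yl)-5-[(2S)-lavandulyl]-2,9-dioxobicyclo[3.3.1]non-3-en-7-yl]ethanethioate | C=C(C)[C@@H](CC=C(C)C)C[C@@]12C[C@@H](CC(=O)SCC)C(C)(C)[C@@](CC=C(C)C)(C(=O)C(C(=O)c3cccc(O)c3)=C1O)C2=O
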